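The route builds ring A onto the ring B oxygen, so no crowded diaryl ether coupling is needed. The C1–C6 and C4–C5 bonds of the benzoate ring are disconnected to the ethynyl ether of a protected ring B phenol and a 2-pyrone-3-carboxylate. One thermal operation (inverse-demand [4+2] cycloaddition, then loss of CO2) should deliver ring A aromatic with aryloxy on C6, ester on C1, methoxy on C2 and bromine on C3. It exploits that C4 and C5 bear only hydrogen beside four contiguous substituents. The precursors are a 2-benzyloxy-6-(silyloxymethyl)-4-methylphenyl ethynyl ether and benzyl 5-bromo-4-methoxy-2-pyrone-3-carboxylate; bromine later becomes the (R)-configured diol side chain.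

Key step: step 11

Remark: the carbinol carbon of the target is (R) (OH > ring A carbon > CH2 > H). Ring A is numbered C1 (carboxyl), C2 (OMe), C3 (side chain), C6 (aryloxy); the pyrone is numbered O1, C2 (C=O), C3 (ester), C4 (OMe), C5 (Br), C6 (H).

Remark: ArO stands for 2-(benzyloxy)-6-[(tert-butyldimethylsilyloxy)methyl]-4-methylphenoxy. (+)-Ipc2BOMe is B-methoxydiisopinocampheylborane made from (−)-α-pinene, SMILES COB([C@H]1C[C@H]2C[C@@H]([C@@H]1C)C2(C)C)[C@H]1C[C@H]2C[C@@H]([C@@H]1C)C2(C)C.

Remark on design: ring B is taken from 2-hydroxy-4-methylbenzaldehyde, so its two oxygens are introduced one after the other and never have to be told apart. The pyrone ester is benzyl because the 2,6-disubstituted benzoate of ring A can then be freed by hydrogenolysis instead of saponification. The ethynyl ether is made directly before the union and not stored.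

Step 1
Reactants: 1 2-hydroxy-4-methylbenzaldehyde
Product: 2 2-(benzyloxy)-4-methylbenzaldehyde
Conditions: BnBr, K2CO3, DMF, 60 °C
Reagents that add atoms: benzyl bromide, BrCc1ccccc1
Why: Williamson etherification of the only hydroxyl group, whose phenoxide is alkylated cleanly by benzyl bromide under carbonate conditions.

Step 2
Reactants: 2 2-(benzyloxy)-4-methylbenzaldehyde
Product: 4 2-(benzyloxy)-4-methylphenol, via aryl formate 3 (not isolated)
Conditions: mCPBA, CH2Cl2, rt; then K2CO3 (cat.), MeOH, rt
Reagents that add atoms: 3-chloroperoxybenzoic acid, O=C(OO)c1cccc(Cl)c1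
Why: Baeyer–Villiger oxidation of an aldehyde on a ring carrying an ortho benzyloxy and a para methyl donor should proceed with aryl migration to the formate, which mild methanolysis converts to the phenol.

Step 3
Reactants: 4 2-(benzyloxy)-4-methylphenol
Product: 5 2-(benzyloxy)-6-(hydroxymethyl)-4-methylphenol
Conditions: 37% aq. CH2O (excess), NaOH, H2O/THF, rt
Reagents that add atoms: formaldehyde, C=O
Why: Lederer–Manasse hydroxymethylation, in which the phenoxide is C-nucleophilic only ortho and para to oxygen, so with para blocked by methyl and one ortho position by benzyloxy the formaldehyde should enter only at C6, excess formaldehyde at room temperature holding back diarylmethane condensation.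

Step 4
Reactants: 5 2-(benzyloxy)-6-(hydroxymethyl)-4-methylphenol
Product: 6 2-(benzyloxy)-6-[(tert-butyldimethylsilyloxy)methyl]-4-methylphenol
Conditions: TBSCl, imidazole, CH2Cl2, 0 °C
Reagents that add atoms: tert-butyldimethylsilyl chloride, CC(C)(C)[Si](C)(C)Cl
Why: Silylation of the primary benzylic alcohol should outrun that of the hindered phenol flanked by two ortho substituents, a selectivity established for 2-hydroxybenzyl alcohols.

Step 5
Reactants: 6 2-(benzyloxy)-6-[(tert-butyldimethylsilyloxy)methyl]-4-methylphenol; 7 trichloroethylene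
Product: 9 1-(benzyloxy)-3-[(tert-butyldimethylsilyloxy)methyl]-2-{[(E)-1,2-dichloroethenyl]oxy}-5-methylbenzene, via dichloroacetylene 8 (not isolated)
Conditions: K2CO3, DMF, 70 °C, closed flask under N2
Reagents that add atoms: none
Why: Carbonate dehydrochlorinates trichloroethylene to dichloroacetylene, to which the phenoxide adds in anti fashion (nucleophilic addition to a haloalkyne), the standard entry to aryl (E)-1,2-dichlorovinyl ethers and one that the small electrophile should allow even for a 2,6-disubstituted phenoxide.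

Step 6
Reactants: 9 1-(benzyloxy)-3-[(tert-butyldimethylsilyloxy)methyl]-2-{[(E)-1,2-dichloroethenyl]oxy}-5-methylbenzene
Product: 12 1-(benzyloxy)-3-[(tert-butyldimethylsilyloxy)methyl]-2-(ethynyloxy)-5-methylbenzene, via chloroethynyl ether 10 (not isolated), via lithium acetylide 11 (not isolated)
Conditions: n-BuLi (2.3 equiv), THF, −78 °C; then H2O, −78 °C; cold work-up, used at once
Reagents that add atoms: none
Why: Deprotonation and loss of chloride give the chloroalkyne, chlorine–lithium exchange gives the acetylide and protonation the terminal ynol ether (the established dichlorovinyl ether route to ynol ethers), the benzyl and silyl ethers being inert to n-BuLi at −78 °C.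

Step 7
Reactants: 13 dibenzyl malonate; 14 (E)-3-ethoxyacryloyl chloride
Product: 15 dibenzyl 2-[(E)-3-ethoxyacryloyl]malonate
Conditions: MgCl2, Et3N, MeCN, 0 °C to rt
Reagents that add atoms: none
Why: Magnesium-mediated C-acylation of a malonate (soft enolisation with MgCl2 and Et3N) is the standard route to acylmalonates, the chelated magnesium enolate preventing O-acylation and double acylation.

Step 8
Reactants: 15 dibenzyl 2-[(E)-3-ethoxyacryloyl]malonate
Product: 16 benzyl 4-hydroxy-2-oxo-2H-pyran-3-carboxylate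
Conditions: TFA, H2O (2 equiv), CH2Cl2, rt
Reagents that add atoms: none
Why: Acid-promoted lactonisation in which an ester carbonyl oxygen adds 6-endo to the protonated β-ethoxy enone, ethanol is lost and the 2-benzyloxypyrylium ion is debenzylated, the same ring closure by which alkoxyallylidene malonates give 2-pyrone-3-carboxylates, while the second benzyl ester is stable to TFA at room temperature.

Step 9
Reactants: 16 benzyl 4-hydroxy-2-oxo-2H-pyran-3-carboxylate
Product: 17 benzyl 4-methoxy-2-oxo-2H-pyran-3-carboxylate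
Conditions: Me2SO4, K2CO3, acetone, reflux
Reagents that add atoms: dimethyl sulfate, COS(=O)(=O)OC
Why: O-Alkylation of the vinylogous acid with a hard methylating agent under carbonate conditions should give the 4-methoxy-2-pyrone, as with other 4-hydroxy-2-pyrones, because this isomer keeps the lactone and the conjugated ester.

Step 10
Reactants: 17 benzyl 4-methoxy-2-oxo-2H-pyran-3-carboxylate
Product: 19 benzyl 5-bromo-4-methoxy-2-oxo-2H-pyran-3-carboxylate, via dibromo lactone 18 (not isolated)
Conditions: Br2, CH2Cl2, 0 °C to rt; then Et3N, 0 °C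
Reagents that add atoms: bromine, BrBr
Why: Bromination by addition–elimination, in which bromine adds across the only enol-ether-like double bond (C5=C6, since C3 is blocked and C3=C4 is tetrasubstituted and push–pull) and Et3N removes HBr through loss of the anomeric C6 bromide and the C5 proton, leaving bromine on C5.

Step 11
Reactants: 12 1-(benzyloxy)-3-[(tert-butyldimethylsilyloxy)methyl]-2-(ethynyloxy)-5-methylbenzene; 19 benzyl 5-bromo-4-methoxy-2-oxo-2H-pyran-3-carboxylate
Product: 21 benzyl 6-ArO-3-bromo-2-methoxybenzoate, via bicyclic lactone 20 (not isolated)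
Conditions: PhMe, 110 °C, sealed tube, argon, 12 in 1.5-fold excess
Reagents that add atoms: none
Why: Proposed new method: the electron-rich alkyne of 12 and the electron-poor diene of 19 should combine in an asynchronous inverse-electron-demand Diels–Alder reaction in which the terminal alkyne carbon bonds to pyrone C6 and the oxygen-bearing carbon to C3, giving bridged lactone 20, which loses CO2 by retro-[4+2] to the aromatic benzoate. The closest known reaction type is the cycloaddition of 2-pyrone-3-carboxylates with ketene acetals, ynamines and alkoxyalkynes followed by CO2 loss, which gives benzoates, whereas an aryloxyacetylene has not served as the two-carbon partner. Ring A is closed by intermolecular [4+2] cycloaddition, the C1–C6 and C4–C5 bonds forming in one operation, and is made aromatic by the cycloreversion. No stereocentre is created, since the two bridgehead carbons of 20 become arene carbons. The one selectivity needed is regiochemical and should follow from matched polarity: pyrone C6 is the conjugate-acceptor terminus because attack there places charge on C3 between the lactone and ester carbonyls while the 4-methoxy group deactivates C4, and the alkyne terminus is the nucleophilic end of the ynol ether. An aryl ynol ether has no O-alkyl hydrogen for retro-ene fragmentation to a ketene, so it should tolerate the temperature.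

Step 12
Reactants: 21 benzyl 6-ArO-3-bromo-2-methoxybenzoate
Product: 24 benzyl 6-ArO-3-formyl-2-methoxybenzoate, via arylmagnesium chloride 22 (not isolated), via magnesium hemiaminal 23 (not isolated)
Conditions: iPrMgCl·LiCl, THF, −15 to 0 °C; then DMF, 0 °C to rt; aq. NH4Cl
Reagents that add atoms: N,N-dimethylformamide, CN(C)C=O
Why: Bromine–magnesium exchange with iPrMgCl·LiCl is favoured by the ortho methoxy group and the electron-poor benzoate ring and tolerates the ester shielded by two ortho substituents, and the arylmagnesium is formylated by DMF (Bouveault aldehyde synthesis) through the hemiaminal.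

Step 13
Reactants: 24 benzyl 6-ArO-3-formyl-2-methoxybenzoate
Product: 26 benzyl 6-ArO-3-[(1R)-1-hydroxy-3-methylbut-3-en-1-yl]-2-methoxybenzoate, via borinate ester 25 (not isolated)
Conditions: (+)-Ipc2BOMe, methallylMgCl, Et2O, 0 °C to rt; then 24, −78 °C; NaOH, H2O2, 0 °C to rt
Reagents that add atoms: 2-methylallylmagnesium chloride, CC(=C)C[Mg]Cl
Why: Brown allylboration, in which the methallylborane made in the flask from the (−)-α-pinene-derived borinate adds through a closed chair transition state to the Re face of the aryl aldehyde and so should set the (R) carbinol centre under reagent control, after which oxidative work-up frees the alcohol from the borinate.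

Step 14
Reactants: 26 benzyl 6-ArO-3-[(1R)-1-hydroxy-3-methylbut-3-en-1-yl]-2-methoxybenzoate
Product: 28 benzyl 6-ArO-3-[(1R)-1,3-dihydroxy-3-methylbutyl]-2-methoxybenzoate, via tertiary hydroperoxide 27 (not isolated)
Conditions: Co(acac)2 (cat.), PhSiH3, O2 (1 atm), THF, rt
Reagents that add atoms: dioxygen, O=O
Why: Mukaiyama hydration, in which hydrogen-atom transfer from a cobalt hydride to the 1,1-disubstituted alkene gives the tertiary radical (Markovnikov), O2 traps it and the silane reduces the hydroperoxide, conditions that leave the benzyl groups, the silyl ether and the carbinol centre untouched.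

Step 15
Reactants: 28 benzyl 6-ArO-3-[(1R)-1,3-dihydroxy-3-methylbutyl]-2-methoxybenzoate
Product: 29 benzyl 6-[2-(benzyloxy)-6-(hydroxymethyl)-4-methylphenoxy]-3-[(1R)-1,3-dihydroxy-3-methylbutyl]-2-methoxybenzoate
Conditions: TBAF, THF, 0 °C to rt
Reagents that add atoms: none
Why: Fluoride-induced cleavage of the primary silyl ether is fast at 0 °C, and the benzyl ester, shielded by two ortho substituents, should not be attacked by the basic fluoride.

Step 16
Reactants: 29 benzyl 6-[2-(benzyloxy)-6-(hydroxymethyl)-4-methylphenoxy]-3-[(1R)-1,3-dihydroxy-3-methylbutyl]-2-methoxybenzoate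
Product: 30 3-[(1R)-1,3-dihydroxy-3-methylbutyl]-6-[2-hydroxy-6-(hydroxymethyl)-4-methylphenoxy]-2-methoxybenzoic acid (CNP0452050.1)
Conditions: H2 (1 atm), 10% Pd/C, EtOAc, rt, stopped at full conversion
Reagents that add atoms: none
Why: Hydrogenolysis of the aryl benzyl ether and the benzyl ester over Pd/C under neutral conditions is much faster than reduction of benzylic alcohols, so the hindered acid and the phenol should be freed in one operation with both benzylic carbinols and the (R) centre intact.

Compound list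
1 | 2-hydroxy-4-methylbenzaldehyde | O=Cc1ccc(C)cc1O | starting material
2 | 2-(benzyloxy)-4-methylbenzaldehyde | O=Cc1ccc(C)cc1OCc1ccccc1 | intermediate
3 | 2-(benzyloxy)-4-methylphenyl formate | O=COc1ccc(C)cc1OCc1ccccc1 | intermediate
4 | 2-(benzyloxy)-4-methylphenol | Oc1ccc(C)cc1OCc1ccccc1 | intermediate
5 | 2-(benzyloxy)-6-(hydroxymethyl)-4-methylphenol | OCc1cc(C)cc(OCc2ccccc2)c1O | intermediate
6 | 2-(benzyloxy)-6-[(tert-butyldimethylsilyloxy)methyl]-4-methylphenol | CC(C)(C)[Si](C)(C)OCc1cc(C)cc(OCc2ccccc2)c1O | intermediate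
7 | trichloroethylene | ClC=C(Cl)Cl | starting material
8 | dichloroacetylene | ClC#CCl | intermediate
9 | 1-(benzyloxy)-3-[(tert-butyldimethylsilyloxy)methyl]-2-{[(E)-1,2-dichloroethenyl]oxy}-5-methylbenzene | Cl/C=C(/Cl)Oc1c(OCc2ccccc2)cc(C)cc1CO[Si](C)(C)C(C)(C)C | intermediate
10 | 1-(benzyloxy)-3-[(tert-butyldimethylsilyloxy)methyl]-2-[(chloroethynyl)oxy]-5-methylbenzene | ClC#COc1c(OCc2ccccc2)cc(C)cc1CO[Si](C)(C)C(C)(C)C | intermediate
11 | ({2-(benzyloxy)-6-[(tert-butyldimethylsilyloxy)methyl]-4-methylphenoxy}ethynyl)lithium | [Li]C#COc1c(OCc2ccccc2)cc(C)cc1CO[Si](C)(C)C(C)(C)C | intermediate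
12 | 1-(benzyloxy)-3-[(tert-butyldimethylsilyloxy)methyl]-2-(ethynyloxy)-5-methylbenzene | C#COc1c(OCc2ccccc2)cc(C)cc1CO[Si](C)(C)C(C)(C)C | intermediate
13 | dibenzyl malonate | O=C(CC(=O)OCc1ccccc1)OCc1ccccc1 | starting material
14 | (E)-3-ethoxyacryloyl chloride | CCO/C=C/C(=O)Cl | starting material
15 | dibenzyl 2-[(E)-3-ethoxyacryloyl]malonate | CCO/C=C/C(=O)C(C(=O)OCc1ccccc1)C(=O)OCc1ccccc1 | intermediate
16 | benzyl 4-hydroxy-2-oxo-2H-pyran-3-carboxylate | O=C(OCc1ccccc1)C1=C(O)C=COC1=O | intermediate
17 | benzyl 4-methoxy-2-oxo-2H-pyran-3-carboxylate | O=C(OCc1ccccc1)C1=C(OC)C=COC1=O | intermediate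
18 | benzyl 5,6-dibromo-4-methoxy-2-oxo-5,6-dihydro-2H-pyran-3-carboxylate (racemic) | O=C(OCc1ccccc1)C1=C(OC)C(Br)C(Br)OC1=O | intermediate
19 | benzyl 5-bromo-4-methoxy-2-oxo-2H-pyran-3-carboxylate | O=C(OCc1ccccc1)C1=C(OC)C(Br)=COC1=O | intermediate
20 | benzyl 8-{2-(benzyloxy)-6-[(tert-butyldimethylsilyloxy)methyl]-4-methylphenoxy}-6-bromo-5-methoxy-3-oxo-2-oxabicyclo[2.2.2]octa-5,7-diene-4-carboxylate (racemic) | O=C1OC2C=C(Oc3c(OCc4ccccc4)cc(C)cc3CO[Si](C)(C)C(C)(C)C)C1(C(=O)OCc5ccccc5)C(OC)=C2Br | intermediate
21 | benzyl 6-{2-(benzyloxy)-6-[(tert-butyldimethylsilyloxy)methyl]-4-methylphenoxy}-3-bromo-2-methoxybenzoate | COc1c(Br)ccc(Oc2c(OCc3ccccc3)cc(C)cc2CO[Si](C)(C)C(C)(C)C)c1C(=O)OCc1ccccc1 | intermediate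
22 | [3-(benzyloxycarbonyl)-4-{2-(benzyloxy)-6-[(tert-butyldimethylsilyloxy)methyl]-4-methylphenoxy}-2-methoxyphenyl]magnesium chloride | COc1c([Mg]Cl)ccc(Oc2c(OCc3ccccc3)cc(C)cc2CO[Si](C)(C)C(C)(C)C)c1C(=O)OCc1ccccc1 | intermediate
23 | chloromagnesium alkoxide of benzyl 6-{2-(benzyloxy)-6-[(tert-butyldimethylsilyloxy)methyl]-4-methylphenoxy}-3-[(dimethylamino)(hydroxy)methyl]-2-methoxybenzoate | COc1c(C(O[Mg]Cl)N(C)C)ccc(Oc2c(OCc3ccccc3)cc(C)cc2CO[Si](C)(C)C(C)(C)C)c1C(=O)OCc1ccccc1 | intermediate
24 | benzyl 6-{2-(benzyloxy)-6-[(tert-butyldimethylsilyloxy)methyl]-4-methylphenoxy}-3-formyl-2-methoxybenzoate | COc1c(C=O)ccc(Oc2c(OCc3ccccc3)cc(C)cc2CO[Si](C)(C)C(C)(C)C)c1C(=O)OCc1ccccc1 | intermediate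
25 | diisopinocampheylborinate of alcohol 26 (R at the carbinol carbon) | COc1c([C@H](OB([C@H]2C[C@H]3C[C@@H]([C@@H]2C)C3(C)C)[C@H]2C[C@H]3C[C@@H]([C@@H]2C)C3(C)C)CC(C)=C)ccc(Oc2c(OCc3ccccc3)cc(C)cc2CO[Si](C)(C)C(C)(C)C)c1C(=O)OCc1ccccc1 | intermediate
26 | benzyl 6-{2-(benzyloxy)-6-[(tert-butyldimethylsilyloxy)methyl]-4-methylphenoxy}-3-[(1R)-1-hydroxy-3-methylbut-3-en-1-yl]-2-methoxybenzoate | COc1c([C@H](O)CC(C)=C)ccc(Oc2c(OCc3ccccc3)cc(C)cc2CO[Si](C)(C)C(C)(C)C)c1C(=O)OCc1ccccc1 | intermediate
27 | benzyl 6-{2-(benzyloxy)-6-[(tert-butyldimethylsilyloxy)methyl]-4-methylphenoxy}-3-[(1R)-3-hydroperoxy-1-hydroxy-3-methylbutyl]-2-methoxybenzoate | COc1c([C@H](O)CC(C)(C)OO)ccc(Oc2c(OCc3ccccc3)cc(C)cc2CO[Si](C)(C)C(C)(C)C)c1C(=O)OCc1ccccc1 | intermediate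
28 | benzyl 6-{2-(benzyloxy)-6-[(tert-butyldimethylsilyloxy)methyl]-4-methylphenoxy}-3-[(1R)-1,3-dihydroxy-3-methylbutyl]-2-methoxybenzoate | COc1c([C@H](O)CC(C)(C)O)ccc(Oc2c(OCc3ccccc3)cc(C)cc2CO[Si](C)(C)C(C)(C)C)c1C(=O)OCc1ccccc1 | intermediate
29 | benzyl 6-[2-(benzyloxy)-6-(hydroxymethyl)-4-methylphenoxy]-3-[(1R)-1,3-dihydroxy-3-methylbutyl]-2-methoxybenzoate | COc1c([C@H](O)CC(C)(C)O)ccc(Oc2c(OCc3ccccc3)cc(C)cc2CO)c1C(=O)OCc1ccccc1 | intermediate
30 | 3-[(1R)-1,3-dihydroxy-3-methylbutyl]-6-[2-hydroxy-6-(hydroxymethyl)-4-methylphenoxy]-2-methoxybenzoic acid | COc1c([C@H](O)CC(C)(C)O)ccc(Oc2c(O)cc(C)cc2CO)c1C(=O)O | target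

Total step count: 16 (steps 1–6 ring B fragment, steps 7–10 pyrone, step 11 union, steps 12–16 end game).
Longest linear sequence: 12 steps (steps 1–6, then 11–16).

Steps most likely to fail

Step 11 (proposed new method). The cycloaddition may be slower than thermal consumption of the ynol ether by oligomerisation or by hydration with adventitious water, because the 4-methoxy group raises the LUMO of the pyrone. The fallback uses only known chemistry, sets out from phenol 6 and comes back to the route at aldehyde 24. Commercial 2-bromo-5-fluoroanisole (COc1cc(F)ccc1Br) is deprotonated between fluorine and methoxy with LiN(iPr)2 in THF at −78 °C (directed ortho-metalation) and trapped with benzyl chloroformate to give benzyl 3-bromo-6-fluoro-2-methoxybenzoate F1. Bromine–magnesium exchange with iPrMgCl·LiCl and quenching with DMF give benzyl 6-fluoro-3-formyl-2-methoxybenzoate F2, in which fluorine is para to the formyl group and ortho to the ester. Nucleophilic aromatic substitution by the phenoxide of 6 (K2CO3, DMF, 80 °C) should then give 24. Steps 13–16 follow unchanged, and steps 5–10 and 12 are no longer needed.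

Step 6. The terminal aryl ynol ether may be lost during work-up and concentration, through hydration to the aryl acetate or through oligomerisation. The fallback sets out from dichlorovinyl ether 9 and comes back at 12. The acetylide 11 is generated as before but quenched with Me3SiCl instead of water, giving tert-butyl{[3-(benzyloxy)-5-methyl-2-{[(trimethylsilyl)ethynyl]oxy}benzyl]oxy}dimethylsilane F3, which should survive chromatography and storage. The C-silyl group is removed with K2CO3 in MeOH at 0 °C immediately before use, and the filtered solution of 12 goes straight into step 11.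

Step 16. Over-reduction may occur, that is hydrogenolysis of a benzylic C–O bond, most likely at the electron-rich secondary carbinol of ring A once the free acid is present. The fallback sets out from homoallylic alcohol 26 and comes back at target 30. The secondary alcohol is silylated (TBSOTf, 2,6-lutidine, CH2Cl2, −78 °C) to benzyl 6-{2-(benzyloxy)-6-[(tert-butyldimethylsilyloxy)methyl]-4-methylphenoxy}-3-[(1R)-1-(tert-butyldimethylsilyloxy)-3-methylbut-3-en-1-yl]-2-methoxybenzoate F4. Mukaiyama hydration as in step 14 gives benzyl 6-{2-(benzyloxy)-6-[(tert-butyldimethylsilyloxy)methyl]-4-methylphenoxy}-3-[(1R)-1-(tert-butyldimethylsilyloxy)-3-hydroxy-3-methylbutyl]-2-methoxybenzoate F5. Hydrogenolysis (H2, Pd/C, EtOAc), now with both benzylic oxygens silylated, gives 3-[(1R)-1-(tert-butyldimethylsilyloxy)-3-hydroxy-3-methylbutyl]-6-{2-hydroxy-6-[(tert-butyldimethylsilyloxy)methyl]-4-methylphenoxy}-2-methoxybenzoic acid F6. TBAF in THF then removes both silyl groups to give 30.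

Further compounds
F1 | step 11 | benzyl 3-bromo-6-fluoro-2-methoxybenzoate | O=C(OCc1ccccc1)c1c(F)ccc(Br)c1OC
F2 | step 11 | benzyl 6-fluoro-3-formyl-2-methoxybenzoate | O=Cc1ccc(F)c(C(=O)OCc2ccccc2)c1OC
F3 | step 6 | tert-butyl{[3-(benzyloxy)-5-methyl-2-{[(trimethylsilyl)ethynyl]oxy}benzyl]oxy}dimethylsilane | C[Si](C)(C)C#COc1c(OCc2ccccc2)cc(C)cc1CO[Si](C)(C)C(C)(C)C
F4 | step 16 | benzyl 6-{2-(benzyloxy)-6-[(tert-butyldimethylsilyloxy)methyl]-4-methylphenoxy}-3-[(1R)-1-(tert-butyldimethylsilyloxy)-3-methylbut-3-en-1-yl]-2-methoxybenzoate | COc1c([C@H](O[Si](C)(C)C(C)(C)C)CC(C)=C)ccc(Oc2c(OCc3ccccc3)cc(C)cc2CO[Si](C)(C)C(C)(C)C)c1C(=O)OCc1ccccc1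
F5 | step 16 | benzyl 6-{2-(benzyloxy)-6-[(tert-butyldimethylsilyloxy)methyl]-4-methylphenoxy}-3-[(1R)-1-(tert-butyldimethylsilyloxy)-3-hydroxy-3-methylbutyl]-2-methoxybenzoate | COc1c([C@H](O[Si](C)(C)C(C)(C)C)CC(C)(C)O)ccc(Oc2c(OCc3ccccc3)cc(C)cc2CO[Si](C)(C)C(C)(C)C)c1C(=O)OCc1ccccc1
F6 | step 16 | 3-[(1R)-1-(tert-butyldimethylsilyloxy)-3-hydroxy-3-methylbutyl]-6-{2-hydroxy-6-[(tert-butyldimethylsilyloxy)methyl]-4-methylphenoxy}-2-methoxybenzoic acid | COc1c([C@H](O[Si](C)(C)C(C)(C)C)CC(C)(C)O)ccc(Oc2c(O)cc(C)cc2CO[Si](C)(C)C(C)(C)C)c1C(=O)O
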